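**Assumption:** Locants follow resveratrol-oligomer usage: C7a = O–CH(aryl) of the dihydrofuran, C8a = its neighbour, C7b = CH bearing 4-hydroxyphenyl in the seven-membered ring, C8b = CH bearing the formyl-hydroxyphenyl group. The target is (7aS,8aS,7bS,8bR). The antipode of the chiral acid in step 5 that gives 8aS is fixed by a screen.

## Retrosynthetic overview

1. Vitisinol B ⇐ its hexamethyl ether, by one global O-demethylation.
2. Hexamethyl ether ⇐ one-flask double annulation of an achiral phenolic bis-alkene: chiral-acid hydroalkoxylation closes the dihydrobenzofuran (C7a–O; sets 8a and 7a), then Cu-catalysed anti-carboarylation of the stilbene with an aryl(mesityl)iodonium salt makes C8b–aryl and the seven-membered ring (C7b–aryl; sets 8b and 7b).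
3. Bis-alkene ⇐ Heck coupling with 4-methoxystyrene ⇐ bromo-triarylethene ⇐ benzyl-Grignard addition and dehydration ⇐ o-hydroxybenzophenone.
4. Benzophenone ⇐ Friedel–Crafts acylation of 1-bromo-3,5-dimethoxybenzene; iodonium salt ⇐ arylboronic acid and iodomesitylene diacetate.
5. Ring order: dihydrofuran first, seven-membered carbocycle second, both in the same operation.

## Route

**Step 1**
Reactants: 1 1-bromo-3,5-dimethoxybenzene; 2 3,5-dimethoxybenzoyl chloride
Product: 4 (2-bromo-6-hydroxy-4-methoxyphenyl)(3,5-dimethoxyphenyl)methanone, via methoxy ketone 3 (not isolated)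
Conditions: AlCl3 (3 equiv), CH2Cl2, 0 → 40 °C; aq. HCl
Reagents that add atoms: none
Why: Friedel–Crafts acylation goes para to one OMe and ortho to Br of 1 (the site of its Vilsmeier formylation), and AlCl3 chelated by the new ketone then cleaves only the OMe ortho to C=O (chelation-controlled demethylation); no stereocentre is formed.

**Step 2**
Reactants: 4 (2-bromo-6-hydroxy-4-methoxyphenyl)(3,5-dimethoxyphenyl)methanone; 5 (4-methoxybenzyl)magnesium chloride
Product: 7 3-bromo-2-[1-(3,5-dimethoxyphenyl)-2-(4-methoxyphenyl)ethenyl]-5-methoxyphenol (E/Z mixture), via tertiary alcohol 6 (not isolated)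
Conditions: 5 (3.5 equiv), LaCl3·2LiCl (30 mol %), THF, 0 °C → rt; aq. NH4Cl; then PPTS (cat.), PhMe, 60 °C
Reagents that add atoms: none
Why: 1,2-Grignard addition to the magnesium-chelated o-hydroxybenzophenone (the first equivalent is spent on the phenol) gives a tertiary o-hydroxybenzylic alcohol that dehydrates through its o-quinone methide under mild acid; the E/Z ratio is irrelevant because both isomers converge in step 5, and no stereocentre is formed.

**Step 3**
Reactants: 7 3-bromo-2-[1-(3,5-dimethoxyphenyl)-2-(4-methoxyphenyl)ethenyl]-5-methoxyphenol; 8 4-methoxystyrene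
Product: 9 2-[1-(3,5-dimethoxyphenyl)-2-(4-methoxyphenyl)ethenyl]-5-methoxy-3-[(E)-2-(4-methoxyphenyl)ethenyl]phenol
Conditions: Pd(OAc)2 (5 mol %), P(o-tol)3 (10 mol %), NaOAc, DMA, 110 °C
Reagents that add atoms: none
Why: Mizoroki–Heck coupling of the aryl bromide with the terminal styrene gives the E-stilbene; the phenol and the trisubstituted alkene are inert to Pd(0)/acetate, and no stereocentre is formed.

**Step 4**
Reactants: 10 (5-formyl-2-methoxyphenyl)boronic acid; 11 (diacetoxyiodo)mesitylene
Product: 13 (5-formyl-2-methoxyphenyl)(mesityl)iodonium trifluoromethanesulfonate, via mixed iodane 12 (not isolated)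
Conditions: TfOH (1.0 equiv), CH2Cl2, −30 °C → rt
Reagents that add atoms: trifluoromethanesulfonic acid, OS(=O)(=O)C(F)(F)F
Why: Ipso boron-to-iodine(III) aryl transfer onto the triflic-acid-activated iodane gives the unsymmetrical diaryliodonium triflate regiospecifically (no peracid, so the aldehyde survives); mesityl is the ligand that is not transferred later.

**Step 5**
Reactants: 9 2-[1-(3,5-dimethoxyphenyl)-2-(4-methoxyphenyl)ethenyl]-5-methoxy-3-[(E)-2-(4-methoxyphenyl)ethenyl]phenol; 13 (5-formyl-2-methoxyphenyl)(mesityl)iodonium trifluoromethanesulfonate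
Product: 15 vitisinol B hexamethyl ether (7aS,8aS,7bS,8bR), via ε-viniferin pentamethyl ether 14 (not isolated)
Conditions: chiral IDPi Brønsted acid (5 mol %), 5 Å MS, CHCl3, −20 °C; then 2,6-di-tert-butylpyridine (1.5 equiv), 13 (1.3 equiv), Cu(OTf)2 (10 mol %), DCE, 50 °C
Reagents that add atoms: none
Why: Proposed new method: a confined IDPi acid protonates C8a of the triarylethene while the ortho phenol closes onto the incipient 4-methoxybenzylic cation at C7a (closest known reaction: IDPi-catalysed asymmetric intramolecular hydroalkoxylation of alkenes), which fixes 8aS under catalyst control and 7aS as the trans isomer through reversible C7a–O ionisation, the less basic stilbene being left alone at −20 °C; after buffering, the Cu(III)–aryl from 13 adds to C8b of the stilbene on the face away from the C8a aryl ring and that ring traps the 4-methoxybenzylic cation at C7b from the other face (closest known reaction: Cu-catalysed alkene arylation/Friedel–Crafts carbocyclisation with diaryliodonium salts), so anti-addition across the E-alkene gives 8bR,7bS with H8a and H8b cis.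

**Step 6**
Reactants: 15 vitisinol B hexamethyl ether
Product: 16 vitisinol B (7aS,8aS,7bS,8bR)
Conditions: BBr3 (12 equiv), CH2Cl2, −78 → 0 °C; MeOH/H2O, aq. NaHCO3
Reagents that add atoms: none
Why: BBr3 cleaves the six aryl methyl ethers; C8a and C8b carry no leaving group and cannot epimerise, the benzylic C7a–O bond, if opened, should re-close to the trans-dihydrofuran on aqueous work-up because this ring system is the acid-stable end point of the ε-viniferin manifold, and any benzal bromide formed at the aldehyde hydrolyses back.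

## Compound list

1 | 1-bromo-3,5-dimethoxybenzene | COc1cc(Br)cc(OC)c1 | starting material
2 | 3,5-dimethoxybenzoyl chloride | COc1cc(cc(OC)c1)C(Cl)=O | starting material
3 | (2-bromo-4,6-dimethoxyphenyl)(3,5-dimethoxyphenyl)methanone | COc1cc(OC)cc(c1)C(=O)c1c(Br)cc(OC)cc1OC | intermediate
4 | (2-bromo-6-hydroxy-4-methoxyphenyl)(3,5-dimethoxyphenyl)methanone | COc1cc(OC)cc(c1)C(=O)c1c(Br)cc(OC)cc1O | intermediate
5 | (4-methoxybenzyl)magnesium chloride | COc1ccc(C[Mg]Cl)cc1 | starting material
6 | 1-(2-bromo-6-hydroxy-4-methoxyphenyl)-1-(3,5-dimethoxyphenyl)-2-(4-methoxyphenyl)ethan-1-ol (racemic) | COc1ccc(CC(O)(c2cc(OC)cc(OC)c2)c2c(Br)cc(OC)cc2O)cc1 | intermediate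
7 | 3-bromo-2-[1-(3,5-dimethoxyphenyl)-2-(4-methoxyphenyl)ethenyl]-5-methoxyphenol (E/Z mixture) | COc1ccc(C=C(c2cc(OC)cc(OC)c2)c2c(Br)cc(OC)cc2O)cc1 | intermediate
8 | 4-methoxystyrene | C=Cc1ccc(OC)cc1 | starting material
9 | 2-[1-(3,5-dimethoxyphenyl)-2-(4-methoxyphenyl)ethenyl]-5-methoxy-3-[(E)-2-(4-methoxyphenyl)ethenyl]phenol (E/Z at the triarylethene) | COc1ccc(/C=C/c2cc(OC)cc(O)c2C(=Cc2ccc(OC)cc2)c2cc(OC)cc(OC)c2)cc1 | intermediate
10 | (5-formyl-2-methoxyphenyl)boronic acid | COc1ccc(C=O)cc1B(O)O | starting material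
11 | (diacetoxyiodo)mesitylene | CC(=O)OI(OC(C)=O)c1c(C)cc(C)cc1C | starting material
12 | acetoxy(mesityl)-λ3-iodanyl trifluoromethanesulfonate | CC(=O)OI(OS(=O)(=O)C(F)(F)F)c1c(C)cc(C)cc1C | intermediate
13 | (5-formyl-2-methoxyphenyl)(mesityl)iodonium trifluoromethanesulfonate | COc1ccc(C=O)cc1[I+]c1c(C)cc(C)cc1C.[O-]S(=O)(=O)C(F)(F)F | intermediate
14 | (2S,3S)-3-(3,5-dimethoxyphenyl)-6-methoxy-2-(4-methoxyphenyl)-4-[(E)-2-(4-methoxyphenyl)ethenyl]-2,3-dihydro-1-benzofuran (ε-viniferin pentamethyl ether) | COc1ccc(/C=C/c2cc(OC)cc3c2[C@H](c2cc(OC)cc(OC)c2)[C@@H](c2ccc(OC)cc2)O3)cc1 | intermediate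
15 | vitisinol B hexamethyl ether (7aS,8aS,7bS,8bR; all six phenols as OMe) | O=Cc1ccc(OC)c([C@H]2c3cc(OC)cc4c3[C@H](c3cc(OC)cc(OC)c3[C@@H]2c2ccc(OC)cc2)[C@@H](c2ccc(OC)cc2)O4)c1 | intermediate
16 | vitisinol B (7aS,8aS,7bS,8bR) | O=Cc1ccc(O)c([C@H]2c3cc(O)cc4c3[C@H](c3cc(O)cc(O)c3[C@@H]2c2ccc(O)cc2)[C@@H](c2ccc(O)cc2)O4)c1 | target

## Step count and risks

Total steps: 6. Longest linear sequence: 5 (steps 1, 2, 3, 5, 6; step 4 is a one-step side branch).

**Step 5 (most likely to fail).** The hydroalkoxylation has no direct precedent on a triarylethene and its ee is unknown. The acid may also cyclise the stilbene before the dihydrofuran closes. In the copper stage, direct arylation of the dimethoxyarene or O-trapping by the ortho-OMe of the new aryl group can compete with the seven-ring closure.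
Fallback: set out from 4 and return at 14. Alkylate the phenol of 4 with 4-methoxybenzyl chloride/K2CO3 to give (2-bromo-4-methoxy-6-[(4-methoxybenzyl)oxy]phenyl)(3,5-dimethoxyphenyl)methanone F1. Condense with hydrazine to the hydrazone F2 and oxidise with MnO2 to the diaryldiazomethane F3. Rh2(S-PTAD)4 (or its antipode) then inserts the donor/donor carbene into the benzylic O–CH2 bond, giving mainly the cis-(2R,3S)-4-bromo-2,3-diaryl-2,3-dihydrobenzofuran F4. TFA epimerises C2 to the trans-(2S,3S)-bromide F5. Heck coupling of F5 with 8 gives 14, now isolated, which is treated with 13 under the copper conditions alone to reach 15. The hindered hydrazone formation is the weak point of this detour.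

**Step 6.** Lewis-acidic demethylation next to a 4-oxybenzylic ether may open or scramble the dihydrofuran or give partial cleavage.
Fallback: set out from 15 and return at 16. Protect the aldehyde with ethylene glycol/PPTS as the 1,3-dioxolane of vitisinol B hexamethyl ether F6. Cleave the methyl ethers nucleophilically with NaSEt in DMF at 130 °C to the 1,3-dioxolane of vitisinol B F7. Hydrolyse the acetal with dilute aqueous HCl in THF to 16.

**Step 2.** The ketone is flanked by Br and a phenoxide, so benzyl-Grignard addition may stall or give Wurtz coupling.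
Fallback: set out from 4 and return at 7. Add the smaller MeMgBr and dehydrate to 3-bromo-2-[1-(3,5-dimethoxyphenyl)ethenyl]-5-methoxyphenol F8. Heck-arylate its terminal CH2 with 4-iodoanisole (Pd(OAc)2, Ag2CO3; C–I reacts before the hindered C–Br) to give 7.

Further compounds
F1 | step 5 | (2-bromo-4-methoxy-6-[(4-methoxybenzyl)oxy]phenyl)(3,5-dimethoxyphenyl)methanone | COc1ccc(COc2cc(OC)cc(Br)c2C(=O)c2cc(OC)cc(OC)c2)cc1
F2 | step 5 | [(2-bromo-4-methoxy-6-[(4-methoxybenzyl)oxy]phenyl)(3,5-dimethoxyphenyl)methylidene]hydrazine | COc1ccc(COc2cc(OC)cc(Br)c2C(=NN)c2cc(OC)cc(OC)c2)cc1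
F3 | step 5 | 1-bromo-2-[diazo(3,5-dimethoxyphenyl)methyl]-5-methoxy-3-[(4-methoxybenzyl)oxy]benzene | COc1ccc(COc2cc(OC)cc(Br)c2C(=[N+]=[N-])c2cc(OC)cc(OC)c2)cc1
F4 | step 5 | (2R,3S)-4-bromo-3-(3,5-dimethoxyphenyl)-6-methoxy-2-(4-methoxyphenyl)-2,3-dihydro-1-benzofuran (cis) | Brc1cc(OC)cc2c1[C@H](c1cc(OC)cc(OC)c1)[C@H](c1ccc(OC)cc1)O2
F5 | step 5 | (2S,3S)-4-bromo-3-(3,5-dimethoxyphenyl)-6-methoxy-2-(4-methoxyphenyl)-2,3-dihydro-1-benzofuran (trans) | Brc1cc(OC)cc2c1[C@H](c1cc(OC)cc(OC)c1)[C@@H](c1ccc(OC)cc1)O2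
F6 | step 6 | 1,3-dioxolane of vitisinol B hexamethyl ether | C1COC(O1)c1ccc(OC)c([C@H]2c3cc(OC)cc4c3[C@H](c3cc(OC)cc(OC)c3[C@@H]2c2ccc(OC)cc2)[C@@H](c2ccc(OC)cc2)O4)c1
F7 | step 6 | 1,3-dioxolane of vitisinol B | C1COC(O1)c1ccc(O)c([C@H]2c3cc(O)cc4c3[C@H](c3cc(O)cc(O)c3[C@@H]2c2ccc(O)cc2)[C@@H](c2ccc(O)cc2)O4)c1
F8 | step 2 | 3-bromo-2-[1-(3,5-dimethoxyphenyl)ethenyl]-5-methoxyphenol | C=C(c1cc(OC)cc(OC)c1)c1c(Br)cc(OC)cc1O
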